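Assumption: the target has no stereocentre and no stereogenic double bond, so it is achiral and no stereocontrol is needed; the tether is read as fourteen CH2 groups.

**Retrosynthetic overview**
1. Both ring–CH2 bonds of the tether are cut last: target ⇒ two copies of 2-hydroxy-5-methoxy-6-methyl-1,4-benzoquinone plus hexadecanedioic acid (double decarboxylative radical C–H alkylation at the only free ring carbon).
2. Key disconnection: the ring C–OH bond of that monomer ⇒ 2-methoxy-3-methyl-1,4-benzoquinone, by redox-neutral oxygen-atom transfer from a pyridine N-oxide to C5–H (new C–O bond-forming step that fixes the OH/OMe/Me pattern).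
3. The methoxyquinone ⇒ 3-methoxy-2-methylphenol by aerobic para-oxidation; the adjacent OMe/Me pair is bought in.
4. No ring is built: both six-membered rings come intact from the phenol, are oxygenated first (C=O, then C–OH) and joined last.

**Route**

Step 1
Reactants: 1 3-methoxy-2-methylphenol
Product: 2 2-methoxy-3-methylcyclohexa-2,5-diene-1,4-dione (2-methoxy-3-methyl-1,4-benzoquinone)
Conditions: Co(salen) (N,N'-bis(salicylidene)ethylenediaminocobalt, C16H14CoN2O2, 5 mol %), O2 (1 atm), DMF, 23 °C, 16 h
Reagents that add atoms: dioxygen, O=O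
Why: The divalent cobalt complex binds O2, abstracts the phenolic hydrogen and delivers oxygen to the free para carbon (salcomine phenol-to-para-quinone oxidation, which works on related alkyl methoxyphenols), leaving OMe and Me untouched; no stereocentre is formed.

Step 2
Reactants: 2 2-methoxy-3-methylcyclohexa-2,5-diene-1,4-dione
Product: 4 2-hydroxy-5-methoxy-6-methylcyclohexa-2,5-diene-1,4-dione, via N-aryloxylutidinium adduct 3 (not isolated)
Conditions: 2,6-lutidine N-oxide (1.3 equiv, added over 2 h), Sc(OTf)3 (10 mol %), 4 Å MS, MeCN, 0 to 40 °C, N2; then 1 M HCl wash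
Reagents that add atoms: 2,6-lutidine N-oxide (2,6-dimethylpyridine 1-oxide), Cc1cccc(C)[n+]1[O-]
Why: Proposed new method: redox-neutral C–H hydroxylation of a quinone by oxygen-atom transfer from an amine N-oxide. Sc(OTf)3 chelated by C1=O and the 2-OMe oxygen activates the C1 enone, and the N-oxide oxygen adds in an oxa-Michael sense at C5. This is the site where amines, thiols and acetate add to 2-methoxyquinones, because attack there keeps the vinylogous-ester C4=O intact. Enolisation gives the N-aryloxypyridinium hydroquinone 3, whose ortho phenoxide expels 2,6-lutidine by N–O heterolysis, the N–O bond serving as internal two-electron oxidant. The resulting hydroxy-ortho-quinone tautomerises to 4. The hindered lutidine cannot add to the quinone, and the acidic product, held as its lutidinium salt, resists a second addition. Closest known reaction types are the Ganem/Kornblum oxidation of alkyl halides by amine N-oxides and the Thiele–Winter acetoxylation (same regiochemistry); no stereocentre is formed.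

Step 3
Reactants: 4 2-hydroxy-5-methoxy-6-methylcyclohexa-2,5-diene-1,4-dione (2.6 equiv), 5 hexadecanedioic acid (1.0 equiv)
Product: 7 3,3'-(tetradecane-1,14-diyl)bis(2-hydroxy-5-methoxy-6-methylcyclohexa-2,5-diene-1,4-dione), via monoalkylated carboxylic acid 6 (not isolated)
Conditions: AgNO3 (0.4 equiv), (NH4)2S2O8 (3.0 equiv, aq., added over 1 h), MeCN/H2O (1:1), 75 °C
Reagents that add atoms: none
Why: Silver-catalysed persulfate decarboxylation (Kochi–Anderson/Jacobsen–Torssell radical alkylation, established for hydroxyquinones) converts each carboxyl group of 5 into a nucleophilic primary alkyl radical that adds to the only unsubstituted ring carbon of 4; reoxidation restores the quinone, giving acid 6 and then the symmetrical bis-quinone 7, with no stereocentre formed.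

**Compound list**
1 | 3-methoxy-2-methylphenol | COc1cccc(O)c1C | starting material
2 | 2-methoxy-3-methylcyclohexa-2,5-diene-1,4-dione | COC1=C(C)C(=O)C=CC1=O | intermediate
3 | 2-[(2,6-dimethylpyridin-1-ium-1-yl)oxy]-4-hydroxy-5-methoxy-6-methylphenolate (zwitterion) | Cc1cccc(C)[n+]1Oc1cc(O)c(OC)c(C)c1[O-] | intermediate
4 | 2-hydroxy-5-methoxy-6-methylcyclohexa-2,5-diene-1,4-dione | COC1=C(C)C(=O)C(O)=CC1=O | intermediate
5 | hexadecanedioic acid | OC(=O)CCCCCCCCCCCCCCC(O)=O | starting material
6 | 15-(2-hydroxy-5-methoxy-4-methyl-3,6-dioxocyclohexa-1,4-dien-1-yl)pentadecanoic acid | COC1=C(C)C(=O)C(O)=C(CCCCCCCCCCCCCCC(O)=O)C1=O | intermediate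
7 | 3,3'-(tetradecane-1,14-diyl)bis(2-hydroxy-5-methoxy-6-methylcyclohexa-2,5-diene-1,4-dione) | COC1=C(C)C(=O)C(O)=C(CCCCCCCCCCCCCCC2=C(O)C(=O)C(C)=C(OC)C2=O)C1=O | target

**Totals**
Total step count: 3. Longest linear sequence: 3 (1 → 2 → 4 → 7).

**Steps most likely to fail, with fallbacks**

Step 2 (the new N-oxide hydroxylation) is the riskiest. The N-oxide may be too weak a nucleophile, the product may bind and inhibit Sc(OTf)3, or some C6 attack may occur. The fallback uses known chemistry, sets out from 2 and comes back at 4. Thiele–Winter acetoxylation of 2 (Ac2O, cat. H2SO4, 23 °C) gives 5-methoxy-6-methylbenzene-1,2,4-triyl triacetate F3 with the acetoxy group at the same C5 position. Acid methanolysis (HCl, MeOH, reflux, N2) gives 5-methoxy-6-methylbenzene-1,2,4-triol F4, which is oxidised by air or aqueous FeCl3 to 4.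

Step 3 (double radical alkylation) is next. Two decarboxylation/addition events on one diacid with a persulfate-sensitive hydroxyquinone may give only a modest yield, with acid 6 left over. The fallback sets out from 4 and comes back at 7, replacing the radical step by an ionic three-component reductive alkylation. Tetradecanedial F5 is made from commercial tetradecane-1,14-diol (TEMPO, PhI(OAc)2, CH2Cl2). It is condensed with 4 (2.1 equiv) under L-proline catalysis (20 mol %, CH2Cl2, 23 °C) in a double Knoevenagel reaction to give 3,3'-(tetradecane-1,14-diylidene)bis(5-methoxy-6-methylcyclohex-5-ene-1,2,4-trione) F6, with alkene geometry uncontrolled and irrelevant. F6 is reduced in the same flask by Hantzsch ester (diethyl 2,6-dimethyl-1,4-dihydropyridine-3,5-dicarboxylate, 2.2 equiv) to 7.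

Step 1 (aerobic oxidation) is the least risky. The phenol has a free ortho position, so oxidative coupling or ortho-quinone formation could lower the yield. The fallback sets out from 1 and comes back at 2 by a two-stage ionic para-hydroxylation. Elbs persulfate oxidation (K2S2O8, aq. KOH, 0 to 20 °C) gives potassium 4-hydroxy-2-methoxy-3-methylphenyl sulfate F1. Hydrolysis (aq. HCl, 80 °C) gives 2-methoxy-3-methylbenzene-1,4-diol F2, which is oxidised with aqueous FeCl3 (or Ag2O in Et2O) to 2.

**Further compounds**
F1 | step 1 | potassium 4-hydroxy-2-methoxy-3-methylphenyl sulfate | COc1c(OS(=O)(=O)[O-])ccc(O)c1C.[K+]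
F2 | step 1 | 2-methoxy-3-methylbenzene-1,4-diol | COc1c(O)ccc(O)c1C
F3 | step 2 | 5-methoxy-6-methylbenzene-1,2,4-triyl triacetate | CC(=O)Oc1cc(OC(C)=O)c(OC)c(C)c1OC(C)=O
F4 | step 2 | 5-methoxy-6-methylbenzene-1,2,4-triol | COc1c(O)cc(O)c(O)c1C
F5 | step 3 | tetradecanedial | O=CCCCCCCCCCCCCC=O
F6 | step 3 | 3,3'-(tetradecane-1,14-diylidene)bis(5-methoxy-6-methylcyclohex-5-ene-1,2,4-trione), alkene geometry not controlled | COC1=C(C)C(=O)C(=O)C(=CCCCCCCCCCCCCC=C2C(=O)C(=O)C(C)=C(OC)C2=O)C1=O
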